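## Retrosynthetic overview

1. The butenolide ring is bought intact (4-bromofuran-2(5H)-one) and joined last by Suzuki coupling to an (E,E)-dienyl boronate made from the enal end of a farnesol-derived chain.
2. The isobutenyl group comes from a Wittig reaction on a lactone C5 aldehyde, itself made from the C5 carboxylic acid that the key step delivers.
3. The α-alkylidene-γ-butyrolactone arises by Ireland–Claisen ring contraction of a seven-membered 1,4-dioxepane-2,5-dione: one [3,3] shift forms the lactone C4–C5 bond, closes the lactone, sets C5 by chirality transfer and fixes the (Z)-alkylidene geometry.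
4. Enabling feature: in the dioxepanedione the exocyclic C6=CH2, the acyloxy-bearing stereocentre C7 and the enolisable glycolate C3H2 become, after enolisation, the 1,5-diene C3=C2–O1–C7–C6=CH2; the C7–O1 bond of this temporary ring is the one that breaks.
5. Ring order: dioxepanedione first (asymmetric Morita–Baylis–Hillman adduct, bromoacetylation, carboxylate alkylation), then the γ-lactone by contraction, then attachment of the butenolide.

Key step: step 9

Remark (assumption on the chemistry): α-isocupreine, the pseudo-enantiomer of β-isocupreidine, is taken to give the (3S) Morita–Baylis–Hillman adduct. Lactone positions are numbered O1, C2 (C=O), C3 (alkylidene carbon), C4 (CH2), C5 (CH–O); dioxepanedione positions are O1, C2 (C=O), C3 (CH2), O4, C5 (C=O), C6 (C=CH2), C7 (CH).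

## Route

Step 1
Reactants: 1 (2E,6E)-farnesol
Product: 2 farnesyl tert-butyldimethylsilyl ether
Conditions: TBSCl, imidazole, CH2Cl2, 0 °C to rt
Reagents that add atoms: tert-butyldimethylsilyl chloride, CC(C)(C)[Si](C)(C)Cl
Why: Silyl ether protection of the primary allylic alcohol, so that the far chain end survives the basic, acylating and hydride steps and can be released with fluoride late in the route.

Step 2
Reactants: 2 farnesyl silyl ether
Product: 3 terminal bromohydrin (racemic)
Conditions: NBS, THF/H2O, 0 °C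
Reagents that add atoms: N-bromosuccinimide, O=C1CCC(=O)N1Br; water, O
Why: Terminal-selective bromohydrin formation (electrophilic bromination of the most exposed trisubstituted alkene of the coiled polyene in aqueous THF, Markovnikov capture by water); the racemic centre is destroyed in step 4.

Step 3
Reactants: 3 bromohydrin
Product: 4 terminal epoxide (racemic)
Conditions: K2CO3, MeOH, rt
Reagents that add atoms: none
Why: Intramolecular Williamson etherification of the bromohydrin alkoxide closes the epoxide.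

Step 4
Reactants: 4 epoxide
Product: 5 (4E,8E)-10-silyloxy-4,8-dimethyldeca-4,8-dienal
Conditions: H5IO6, THF/Et2O, 0 °C
Reagents that add atoms: none
Why: Periodic acid opens the epoxide to the glycol and cleaves it (glycol cleavage), which should give the aldehyde and acetone without touching the trisubstituted alkenes.

Step 5
Reactants: 5 dienal; 6 1,1,1,3,3,3-hexafluoropropan-2-yl acrylate
Product: 7 (3S)-Morita–Baylis–Hillman hexafluoroisopropyl ester
Conditions: α-isocupreine (10 mol %), DMF, −55 °C
Reagents that add atoms: none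
Why: Enantioselective Morita–Baylis–Hillman reaction; the quinuclidine nitrogen of the cinchona-derived catalyst adds to the activated acrylate and its phenolic OH organises the aldol and proton-transfer steps, so catalyst control should set the (3S) carbinol centre.

Step 6
Reactants: 7 hexafluoroisopropyl ester
Product: 8 (3S)-3-hydroxy-2-methylidene acid
Conditions: LiOH, THF/H2O, 0 °C; then 1 M HCl to pH 3
Reagents that add atoms: LiOH (lithium hydroxide), [Li+].[OH-]
Why: Saponification; the hexafluoroisopropyl ester is an activated ester and should hydrolyse under conditions that leave the silyl ether and the allylic carbinol untouched.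

Step 7
Reactants: 8 hydroxy acid; 9 bromoacetyl bromide
Product: 10 (3S)-3-(bromoacetoxy)-2-methylidene acid
Conditions: pyridine, CH2Cl2, −20 °C
Reagents that add atoms: none
Why: O-acylation of the secondary allylic alcohol by the acyl bromide, the usual first stage of unsymmetrical dilactone synthesis from hydroxy acids; the stereocentre is not involved.

Step 8
Reactants: 10 bromoacetoxy acid
Product: 11 (7S)-7-alkyl-6-methylidene-1,4-dioxepane-2,5-dione
Conditions: NaHCO3, DMF, high dilution (slow addition), rt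
Reagents that add atoms: none
Why: Intramolecular carboxylate alkylation (7-exo-tet SN2 on the α-bromo ester), the known closure of 1,4-dioxane- and 1,4-dioxepane-2,5-diones; high dilution should favour the ring over oligomers.

Step 9
Reactants: 11 dioxepanedione
Product: 14 (2R,4Z)-4-alkylidene-5-oxooxolane-2-carboxylic acid, via silyl ketene acetal 12 (not isolated), via silyl ester 13 (not isolated)
Conditions: TBSOTf, iPr2NEt, toluene, 0 °C to 80 °C; then citric acid, THF/H2O, rt
Reagents that add atoms: none
Why: Proposed new method: soft enolisation at the only enolisable position of 11 (the glycolate C3H2) should give the ring-constrained silyl ketene acetal 12, whose C3=C2–O1–C7–C6=CH2 array should undergo an Ireland–Claisen [3,3] shift that joins C3 to the exocyclic methylene carbon, breaks the allylic C7–O1 bond and contracts the seven-membered ring to the γ-lactone. The closest known reactions are the Ireland–Claisen ring contraction of lactone silyl ketene acetals and the acyclic ester-enolate Claisen rearrangement of Morita–Baylis–Hillman esters; neither has been shown for a dilactone in which a two-atom tether (O4–C5) links the ketene acetal terminus to the central carbon of the allyl unit. The lactone closes through the new C4–C5 bond in a bridged, bicyclo[3.2.1]-like chair transition state; towards the acrylate C=CH2 this is a 5-endo-trig attack, which a stepwise Michael addition would not tolerate but a concerted shift with simultaneous C7–O1 cleavage should, helped by matched polarity (nucleophilic ketene acetal carbon, electrophilic acrylate β-carbon). The new stereocentre C5 is set by chirality transfer from C7: the ring fixes the ketene acetal geometry (both ring oxygens cis) and the side chain should take the equatorial site to avoid a 1,3-diaxial contact with the silyloxy group, so (7S) should give (5R). The same equatorial placement puts the chain cis to the lactone carbonyl, which is the required (Z)-alkylidene geometry. The step needs enolisation only at the glycolate CH2 (no other acidic C–H is present) and no O-to-C acyl shift of the α-acyloxy enolate, which silyl triflate and amine should secure where a lithium enolate might not.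

Step 10
Reactants: 14 lactone acid
Product: 16 (3Z,5R)-5-(hydroxymethyl) lactone, via mixed carbonic anhydride 15 (not isolated)
Conditions: i-BuOCOCl, N-methylmorpholine, THF, −15 °C; then NaBH4, H2O, −15 to 0 °C
Reagents that add atoms: none
Why: Mixed-anhydride activation followed by borohydride reduction takes the acid to the primary alcohol, while the lactone and the conjugated trisubstituted alkene, both slow towards NaBH4 at this temperature, should survive.

Step 11
Reactants: 16 hydroxymethyl lactone
Product: 17 (2R,4Z)-4-alkylidene-5-oxooxolane-2-carbaldehyde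
Conditions: Dess–Martin periodinane, CH2Cl2, 0 °C to rt
Reagents that add atoms: none
Why: Dess–Martin oxidation under near-neutral conditions should give the α-acyloxy aldehyde without epimerising C5; it is used crude.

Step 12
Reactants: 17 lactone aldehyde; 18 isopropyltriphenylphosphonium iodide
Product: 19 (3Z,5R)-5-(2-methylprop-1-enyl) lactone silyl ether
Conditions: n-BuLi, THF, 0 °C (ylide); then 17, −78 to 0 °C
Reagents that add atoms: none
Why: Wittig olefination with the non-stabilised isopropylidene ylide; the new alkene carries two identical methyl groups, so no geometry arises, and addition to the aldehyde at −78 °C should outrun enolisation.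

Step 13
Reactants: 19 silyl ether
Product: 20 allylic alcohol
Conditions: HF·pyridine, pyridine/THF, 0 °C to rt
Reagents that add atoms: none
Why: Fluoride-mediated desilylation under buffered, non-basic conditions that should spare the lactone and its Michael acceptor.

Step 14
Reactants: 20 allylic alcohol
Product: 21 (2E)-enal
Conditions: Dess–Martin periodinane, CH2Cl2, 0 °C
Reagents that add atoms: none
Why: Dess–Martin oxidation of the primary allylic alcohol should give the (E)-enal without isomerisation.

Step 15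
Reactants: 21 enal; 22 2-(dichloromethyl)-4,4,5,5-tetramethyl-1,3,2-dioxaborolane
Product: 23 (E,E)-dienyl pinacol boronate
Conditions: CrCl2, LiI, THF, rt
Reagents that add atoms: none
Why: Takai–Utimoto olefination with the gem-dichromium reagent formed from the dichloromethylboronate; anti elimination from the β-oxido chromium adduct should give the (E)-alkenyl boronate, and divalent chromium reacts only with the aldehyde.

Step 16
Reactants: 23 dienyl boronate; 24 4-bromofuran-2(5H)-one
Product: 25 target
Conditions: PdCl2(dppf) (5 mol %), K3PO4, THF/H2O, rt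
Reagents that add atoms: none
Why: Suzuki–Miyaura coupling of the alkenyl boronate with the vinylogous acyl bromide should proceed with retention of alkene geometry under mildly basic conditions.

## Compound list

1 | (2E,6E)-3,7,11-trimethyldodeca-2,6,10-trien-1-ol (farnesol) | CC(C)=CCC/C(C)=C/CC/C(C)=C/CO | starting material
2 | tert-butyl(dimethyl){[(2E,6E)-3,7,11-trimethyldodeca-2,6,10-trien-1-yl]oxy}silane | CC(C)=CCC/C(C)=C/CC/C(C)=C/CO[Si](C)(C)C(C)(C)C | intermediate
3 | (6E,10E)-3-bromo-12-{[tert-butyl(dimethyl)silyl]oxy}-2,6,10-trimethyldodeca-6,10-dien-2-ol (racemic) | CC(C)(O)C(Br)CC/C(C)=C/CC/C(C)=C/CO[Si](C)(C)C(C)(C)C | intermediate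
4 | tert-butyl{[(2E,6E)-9-(3,3-dimethyloxiran-2-yl)-3,7-dimethylnona-2,6-dien-1-yl]oxy}dimethylsilane (racemic) | CC1(C)OC1CC/C(C)=C/CC/C(C)=C/CO[Si](C)(C)C(C)(C)C | intermediate
5 | (4E,8E)-10-{[tert-butyl(dimethyl)silyl]oxy}-4,8-dimethyldeca-4,8-dienal | O=CCC/C(C)=C/CC/C(C)=C/CO[Si](C)(C)C(C)(C)C | intermediate
6 | 1,1,1,3,3,3-hexafluoropropan-2-yl acrylate | C=CC(=O)OC(C(F)(F)F)C(F)(F)F | starting material
7 | 1,1,1,3,3,3-hexafluoropropan-2-yl (3S,6E,10E)-12-{[tert-butyl(dimethyl)silyl]oxy}-3-hydroxy-6,10-dimethyl-2-methylidenedodeca-6,10-dienoate | C=C(C(=O)OC(C(F)(F)F)C(F)(F)F)[C@@H](O)CC/C(C)=C/CC/C(C)=C/CO[Si](C)(C)C(C)(C)C | intermediate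
8 | (3S,6E,10E)-12-{[tert-butyl(dimethyl)silyl]oxy}-3-hydroxy-6,10-dimethyl-2-methylidenedodeca-6,10-dienoic acid | C=C(C(=O)O)[C@@H](O)CC/C(C)=C/CC/C(C)=C/CO[Si](C)(C)C(C)(C)C | intermediate
9 | bromoacetyl bromide | BrCC(Br)=O | starting material
10 | (3S,6E,10E)-3-[(bromoacetyl)oxy]-12-{[tert-butyl(dimethyl)silyl]oxy}-6,10-dimethyl-2-methylidenedodeca-6,10-dienoic acid | C=C(C(=O)O)[C@@H](OC(=O)CBr)CC/C(C)=C/CC/C(C)=C/CO[Si](C)(C)C(C)(C)C | intermediate
11 | (7S)-7-[(3E,7E)-9-{[tert-butyl(dimethyl)silyl]oxy}-3,7-dimethylnona-3,7-dien-1-yl]-6-methylidene-1,4-dioxepane-2,5-dione | C=C1C(=O)OCC(=O)O[C@H]1CC/C(C)=C/CC/C(C)=C/CO[Si](C)(C)C(C)(C)C | intermediate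
12 | (7S)-2-{[tert-butyl(dimethyl)silyl]oxy}-7-[(3E,7E)-9-{[tert-butyl(dimethyl)silyl]oxy}-3,7-dimethylnona-3,7-dien-1-yl]-6-methylidene-6,7-dihydro-5H-1,4-dioxepin-5-one | C=C1C(=O)OC=C(O[Si](C)(C)C(C)(C)C)O[C@H]1CC/C(C)=C/CC/C(C)=C/CO[Si](C)(C)C(C)(C)C | intermediate
13 | tert-butyl(dimethyl)silyl (2R,4Z)-4-[(4E,8E)-10-{[tert-butyl(dimethyl)silyl]oxy}-4,8-dimethyldeca-4,8-dien-1-ylidene]-5-oxooxolane-2-carboxylate | CC(C)(C)[Si](C)(C)OC(=O)[C@H]1C/C(=C/CC/C(C)=C/CC/C(C)=C/CO[Si](C)(C)C(C)(C)C)C(=O)O1 | intermediate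
14 | (2R,4Z)-4-[(4E,8E)-10-{[tert-butyl(dimethyl)silyl]oxy}-4,8-dimethyldeca-4,8-dien-1-ylidene]-5-oxooxolane-2-carboxylic acid | OC(=O)[C@H]1C/C(=C/CC/C(C)=C/CC/C(C)=C/CO[Si](C)(C)C(C)(C)C)C(=O)O1 | intermediate
15 | mixed anhydride of 14 with isobutyl hydrogen carbonate | CC(C)COC(=O)OC(=O)[C@H]1C/C(=C/CC/C(C)=C/CC/C(C)=C/CO[Si](C)(C)C(C)(C)C)C(=O)O1 | intermediate
16 | (3Z,5R)-3-[(4E,8E)-10-{[tert-butyl(dimethyl)silyl]oxy}-4,8-dimethyldeca-4,8-dien-1-ylidene]-5-(hydroxymethyl)oxolan-2-one | OC[C@H]1C/C(=C/CC/C(C)=C/CC/C(C)=C/CO[Si](C)(C)C(C)(C)C)C(=O)O1 | intermediate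
17 | (2R,4Z)-4-[(4E,8E)-10-{[tert-butyl(dimethyl)silyl]oxy}-4,8-dimethyldeca-4,8-dien-1-ylidene]-5-oxooxolane-2-carbaldehyde | O=C[C@H]1C/C(=C/CC/C(C)=C/CC/C(C)=C/CO[Si](C)(C)C(C)(C)C)C(=O)O1 | intermediate
18 | isopropyltriphenylphosphonium iodide | CC(C)[P+](c1ccccc1)(c1ccccc1)c1ccccc1.[I-] | starting material
19 | (3Z,5R)-3-[(4E,8E)-10-{[tert-butyl(dimethyl)silyl]oxy}-4,8-dimethyldeca-4,8-dien-1-ylidene]-5-(2-methylprop-1-en-1-yl)oxolan-2-one | CC(C)=C[C@H]1C/C(=C/CC/C(C)=C/CC/C(C)=C/CO[Si](C)(C)C(C)(C)C)C(=O)O1 | intermediate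
20 | (3Z,5R)-3-[(4E,8E)-10-hydroxy-4,8-dimethyldeca-4,8-dien-1-ylidene]-5-(2-methylprop-1-en-1-yl)oxolan-2-one | CC(C)=C[C@H]1C/C(=C/CC/C(C)=C/CC/C(C)=C/CO)C(=O)O1 | intermediate
21 | (2E,6E,10Z)-3,7-dimethyl-10-[(5R)-5-(2-methylprop-1-en-1-yl)-2-oxooxolan-3-ylidene]deca-2,6-dienal | CC(C)=C[C@H]1C/C(=C/CC/C(C)=C/CC/C(C)=C/C=O)C(=O)O1 | intermediate
22 | 2-(dichloromethyl)-4,4,5,5-tetramethyl-1,3,2-dioxaborolane | CC1(C)OB(C(Cl)Cl)OC1(C)C | starting material
23 | (3Z,5R)-3-[(4E,8E,10E)-4,8-dimethyl-11-(4,4,5,5-tetramethyl-1,3,2-dioxaborolan-2-yl)undeca-4,8,10-trien-1-ylidene]-5-(2-methylprop-1-en-1-yl)oxolan-2-one | CC(C)=C[C@H]1C/C(=C/CC/C(C)=C/CC/C(C)=C/C=C/B2OC(C)(C)C(C)(C)O2)C(=O)O1 | intermediate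
24 | 4-bromofuran-2(5H)-one | O=C1C=C(Br)CO1 | starting material
25 | (3Z,5R)-3-[(4E,8E,10E)-4,8-dimethyl-11-(5-oxo-2,5-dihydrofuran-3-yl)undeca-4,8,10-trien-1-ylidene]-5-(2-methylprop-1-en-1-yl)oxolan-2-one | CC(C)=C[C@H]1C/C(=C/CC/C(C)=C/CC/C(C)=C/C=C/C2=CC(=O)OC2)C(=O)O1 | target

## Step count and risks

Total steps: 16. Longest linear sequence: 16 steps (1 to 25).

Steps most likely to fail:

Step 9. The bridged [3,3] transition state may be too strained, so that the silyl ketene acetal persists and hydrolyses back to 11. Alternatively an ionic stepwise path may erode the transfer of chirality and the alkene geometry. The fallback uses an acyclic ester-enolate Claisen rearrangement followed by lactonisation; it sets out from 5 and comes back at 14. The Morita–Baylis–Hillman reaction of 5 with 6 is run with β-isocupreidine to give the (3R) hexafluoroisopropyl ester F1. The opposite carbinol configuration is needed because the acyclic chelated ketene acetal has the opposite geometry to the ring-constrained one. Methanolysis (MeOH, Et3N) should give the methyl ester F2, and esterification with [(4-methoxybenzyl)oxy]acetic acid (DCC, DMAP) the glycolate ester F3. LiN(SiMe3)2 and Me3SiCl in THF at −78 °C to rt should give the chelation-controlled (Z)-silyl ketene acetal F4. This should rearrange through a chair transition state to the trimethylsilyl ester F5 and, after aqueous work-up, the (2R,4Z)-acid F6. DDQ should remove the 4-methoxybenzyl group to give the hydroxy acid F7, which with catalytic camphorsulfonic acid should lactonise onto the methyl ester to give 14.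

Step 8. Intermolecular carboxylate alkylation (oligomer formation) may outrun seven-membered ring closure, and the dilactone may ring-open during work-up. The fallback closes the other ester bond; it sets out from 8 and comes back at 11. The carboxylate of 8 (Cs2CO3, DMF) is alkylated with allyl bromoacetate to give the allyl ester F8. Pd(PPh3)4 and morpholine should remove the allyl group to give the seco acid F9. Mixed-anhydride lactonisation (2-methyl-6-nitrobenzoic anhydride, DMAP, high dilution) should then form the ring at the C7–O1 ester bond and give 11.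

Step 12. The basic ylide may enolise the α-acyloxy aldehyde (loss of configuration at C5) or add to and isomerise the (Z)-alkylidene lactone. The fallback avoids a basic reagent; it sets out from 17 and comes back at 19. Nozaki–Hiyama–Kishi addition of 2-bromopropene to 17 (CrCl2, catalytic NiCl2, DMF) should give the allylic alcohol F10; either carbinol epimer serves. Mitsunobu reaction with 2-nitrobenzenesulfonylhydrazide (PPh3, diethyl azodicarboxylate, −30 °C) should give the sulfonylhydrazide F11. On warming this should lose 2-nitrobenzenesulfinic acid to give the allylic diazene F12, and retro-ene loss of N2 with 1,3-transposition of the double bond should give 19.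

## Further compounds

F1 | step 9 | 1,1,1,3,3,3-hexafluoropropan-2-yl (3R,6E,10E)-12-{[tert-butyl(dimethyl)silyl]oxy}-3-hydroxy-6,10-dimethyl-2-methylidenedodeca-6,10-dienoate | C=C(C(=O)OC(C(F)(F)F)C(F)(F)F)[C@H](O)CC/C(C)=C/CC/C(C)=C/CO[Si](C)(C)C(C)(C)C
F2 | step 9 | methyl (3R,6E,10E)-12-{[tert-butyl(dimethyl)silyl]oxy}-3-hydroxy-6,10-dimethyl-2-methylidenedodeca-6,10-dienoate | C=C(C(=O)OC)[C@H](O)CC/C(C)=C/CC/C(C)=C/CO[Si](C)(C)C(C)(C)C
F3 | step 9 | methyl (3R,6E,10E)-12-{[tert-butyl(dimethyl)silyl]oxy}-3-({[(4-methoxybenzyl)oxy]acetyl}oxy)-6,10-dimethyl-2-methylidenedodeca-6,10-dienoate | C=C(C(=O)OC)[C@H](OC(=O)COCc1ccc(OC)cc1)CC/C(C)=C/CC/C(C)=C/CO[Si](C)(C)C(C)(C)C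
F4 | step 9 | (Z)-trimethylsilyl ketene acetal of F3 (4-methoxybenzyloxy cis to trimethylsilyloxy) | C=C(C(=O)OC)[C@H](O/C(O[Si](C)(C)C)=C/OCc1ccc(OC)cc1)CC/C(C)=C/CC/C(C)=C/CO[Si](C)(C)C(C)(C)C
F5 | step 9 | trimethylsilyl (2R,4Z,8E,12E)-14-{[tert-butyl(dimethyl)silyl]oxy}-4-(methoxycarbonyl)-2-[(4-methoxybenzyl)oxy]-8,12-dimethyltetradeca-4,8,12-trienoate | C[Si](C)(C)OC(=O)[C@H](OCc1ccc(OC)cc1)C/C(=C/CC/C(C)=C/CC/C(C)=C/CO[Si](C)(C)C(C)(C)C)C(=O)OC
F6 | step 9 | (2R,4Z,8E,12E)-14-{[tert-butyl(dimethyl)silyl]oxy}-4-(methoxycarbonyl)-2-[(4-methoxybenzyl)oxy]-8,12-dimethyltetradeca-4,8,12-trienoic acid | OC(=O)[C@H](OCc1ccc(OC)cc1)C/C(=C/CC/C(C)=C/CC/C(C)=C/CO[Si](C)(C)C(C)(C)C)C(=O)OC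
F7 | step 9 | (2R,4Z,8E,12E)-14-{[tert-butyl(dimethyl)silyl]oxy}-2-hydroxy-4-(methoxycarbonyl)-8,12-dimethyltetradeca-4,8,12-trienoic acid | OC(=O)[C@H](O)C/C(=C/CC/C(C)=C/CC/C(C)=C/CO[Si](C)(C)C(C)(C)C)C(=O)OC
F8 | step 8 | 2-(allyloxy)-2-oxoethyl (3S,6E,10E)-12-{[tert-butyl(dimethyl)silyl]oxy}-3-hydroxy-6,10-dimethyl-2-methylidenedodeca-6,10-dienoate | C=CCOC(=O)COC(=O)C(=C)[C@@H](O)CC/C(C)=C/CC/C(C)=C/CO[Si](C)(C)C(C)(C)C
F9 | step 8 | {[(3S,6E,10E)-12-{[tert-butyl(dimethyl)silyl]oxy}-3-hydroxy-6,10-dimethyl-2-methylidenedodeca-6,10-dienoyl]oxy}acetic acid | OC(=O)COC(=O)C(=C)[C@@H](O)CC/C(C)=C/CC/C(C)=C/CO[Si](C)(C)C(C)(C)C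
F10 | step 12 | (3Z,5R)-3-[(4E,8E)-10-{[tert-butyl(dimethyl)silyl]oxy}-4,8-dimethyldeca-4,8-dien-1-ylidene]-5-(1-hydroxy-2-methylprop-2-en-1-yl)oxolan-2-one (carbinol epimers) | CC(=C)C(O)[C@H]1C/C(=C/CC/C(C)=C/CC/C(C)=C/CO[Si](C)(C)C(C)(C)C)C(=O)O1
F11 | step 12 | N-{1-[(2R,4Z)-4-alkylidene-5-oxooxolan-2-yl]-2-methylprop-2-en-1-yl}-2-nitrobenzenesulfonohydrazide (alkylidene as in 19) | CC(=C)C(N(N)S(=O)(=O)c1ccccc1[N+](=O)[O-])[C@H]2C/C(=C/CC/C(C)=C/CC/C(C)=C/CO[Si](C)(C)C(C)(C)C)C(=O)O2
F12 | step 12 | allylic monoalkyl diazene derived from F11 | CC(=C)C(N=N)[C@H]1C/C(=C/CC/C(C)=C/CC/C(C)=C/CO[Si](C)(C)C(C)(C)C)C(=O)O1
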